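Readings and results were computed for substances that don't exist; noise was put on by code.

Early on the flask says little. At 4.00 h the south-west run still shows 93% electrophile and 2% target, because about a quarter of the nucleophile has been fed by then. So the figure to watch is the fraction of electrophile left, read late.

in all of them: electrophile 0.050 M

| charge | nucleophile | free base | scavenger | remark | time |
|---|---|---|---|---|---|
| south-west | 0.050 M (fed, over 15 h) | 0.071 M | 0.075 M | run made earlier |  |
| east | 0.050 M (fed, over 15 h) | 0.086 M | 0.075 M | run made earlier |  |
| alpha | 0.0500 M (fed, over 15 h) | 0.120 M | 0.0750 M |  | 15 h |
| zeta | 0.0500 M (fed, over 15 h) | 0.0550 M | 0.0750 M |  | 15 h |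
| theta | 0.0500 M (fed, over 15 h) | 0.0830 M | 0.0750 M |  | 15 h |

- south-west (time / h: electrophile / %, target / %): 1.33: 102, 0; 4.00: 93, 2; 8.00: 88, 11; 10.0: 88, 14; 15.0: 72, 25
- east (time / h: electrophile / %, target / %): 1.33: 100, 3; 2.50: 97, 5; 4.00: 97, 1; 8.00: 89, 6; 15.0: 73, 25

(standard deviation of a reading: 2 percentage points)

1. part of the electrophile that has reacted at the end, alpha
2. part of the electrophile that has reacted at the end, zeta
3. part of the electrophile that has reacted at the end, theta
4. what raising the concentration of free base from its lowest to its highest value here does to the part of the electrophile that has reacted (changes below 5 percentage points count as none) (no change / it rises / it falls)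



If electrophile and nucleophile react in one step, first order in each, the negative logarithm of the fraction left equals a rate constant times the exposure, the time integral of the nucleophile concentration. The two runs end with a mean of 72.5% left. The steady feed, with no reaction, gives an exposure of 1350 M·s. Reaction removes nucleophile, and if the loss grows with the square of time, the exposure falls to 1100 M·s. Dividing gives the read rate constant 1.05 M⁻¹ h⁻¹, a reading with the scatter of the runs.

Two chemists dispute what free base does. The first holds that base does not enter the exposure. Every new flask then ends like the old runs, with 27.5% reacted, and this is the reckoning to commit to. The forecast agrees closely, with 27% for alpha, 27% for zeta, 27% for theta, and no change. Its ground: “Base is in excess of nucleophile in every charge, even at 0.055 M, so it is probably not limiting.”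

The second chemist answers that the runs barely test this. Suppose the logarithm scales with base to the power 0.5, around their mean base of 0.0785 M. South-west and east should then differ by 2.2 percentage points, while the scatter of a difference is 2.8 points. That order survives, and it gives 23.6% reacted in zeta and 32.8% in alpha. The gap of 9.2 points stands against a margin of 5 points, so the second chemist says it rises.

    electrophile + nucleophile → acid set free + target (k = 1.07 M⁻¹ h⁻¹)
    nucleophile + acid set free ⇌ protonated nucleophile, settled at all times (K = 7210 M⁻¹)
    acid set free + free base ⇌ salt of the base, settled at all times (K = 10000 M⁻¹)
    electrophile + acid set free ⇌ idle adduct, settled at all times (K = 50.0 M⁻¹)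
    acid set free + scavenger → scavenged by-product (k = 120 M⁻¹ h⁻¹)

The flasks give 26.1% in zeta, 26.4% in theta and 26.7% in alpha, a change of 0.55 points: no change. The second view appears in protonated nucleophile, higher in zeta at 0.00405 M than in alpha at 0.00236 M. In zeta, acid set free has a half-life of 0.077 h by the scavenger step alone, far shorter than the electrophile's 13 h by the main step alone. In zeta, acid set free stands at 1.71 × 10⁻⁵ M after 15.0 h. Taking zeta's 73.9% left on to 40 h with equal partners, the read constant gives 37.5% left. The zeta flask then holds 41.1% electrophile, with nucleophile at 31.5%.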